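**Retrosynthetic overview**
1. The target comes from a 13‑chloro‑11‑hydroxy lactone diol by diacetylation; the chlorohydrin comes from chloride opening (at C13) of an 11,13‑spiro‑epoxy lactone.
2. The ten‑membered ring is closed by ring‑closing metathesis at C1=C10 (Z enforced by ring size); the spiro‑epoxide comes from nucleophilic epoxidation of an α‑methylene lactone.
3. The α‑methylene lactone (C6–C7 bond and lactone C–O) comes from a late allylboration/lactonisation joining a western (Z)‑enal (C1–C6, C15) with an eastern 2‑(methoxycarbonyl)allylboronate (C7–C14).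
4. The enal comes from (S)‑epichlorohydrin and ethynyltrimethylsilane (ylide homologation, ynoate, Me2CuLi syn‑carbocupration); the allylboronate comes from (S)‑glycidol and isopropenylmagnesium bromide (Corey–Fuchs ynoate, hydroalumination/ICH2Bpin).
5. Ring order: butyrolactone (step 15), then oxirane (step 16, opened in step 18), then ten‑membered carbocycle (step 17).

Assumption: atoms are labelled with germacrane numbering (ring C1–C10; lactone carbons C11–C13 with C12 the carbonyl; C14 on C10; C15 on C4). In this numbering the target is (1(10)Z,2S,4Z,6R,7R,8R,11S).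

**Western fragment**

Step 1
Reactants: 1 (S)-epichlorohydrin [(2S)-2-(chloromethyl)oxirane]; 2 ethynyltrimethylsilane
Product: 4 (2S)-1-chloro-5-(trimethylsilyl)pent-4-yn-2-ol, via lithium (trimethylsilyl)acetylide 3 (not isolated)
Conditions: 2, nBuLi, THF, −78 °C; BF3·OEt2, then 1, −78 °C; aq. NH4Cl
Reagents that add atoms: none
Why: Yamaguchi‑type BF3‑promoted alkynylation opens the epoxide only at its CH2 terminus, so the chloride and the carbinol stereocentre (future C2, bought in with 1) are untouched.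

Step 2
Reactants: 4 (2S)-1-chloro-5-(trimethylsilyl)pent-4-yn-2-ol
Product: 7 (3S)-hex-1-en-5-yn-3-ol, via silylalkynyl oxirane 5 (not isolated), via silylated enynol 6 (not isolated)
Conditions: Me3SI (4 equiv), nBuLi (3.9 equiv), THF, −20 °C → rt; then MeOH, K2CO3, rt
Reagents that add atoms: trimethylsulfonium iodide, C[S+](C)C.[I-]
Why: Excess dimethylsulfonium methylide closes the chlorohydrin to the terminal epoxide, opens it at CH2 and loses Me2S (Corey–Chaykovsky‑type one‑carbon homologation to the vinyl carbinol) without touching the stereocentre, and methanolic K2CO3 then protodesilylates the alkyne.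

Step 3
Reactants: 7 (3S)-hex-1-en-5-yn-3-ol
Product: 8 tert-butyl[(3S)-hex-1-en-5-yn-3-yloxy]dimethylsilane
Conditions: TBSCl, imidazole, DMF, rt
Reagents that add atoms: tert-butyldimethylsilyl chloride, CC(C)(C)[Si](C)(C)Cl
Why: Silyl ether formation protects the future C2 hydroxyl as a group inert to organolithium, cuprate and hydride reagents.

Step 4
Reactants: 8 tert-butyl[(3S)-hex-1-en-5-yn-3-yloxy]dimethylsilane
Product: 10 methyl (5S)-5-[(tert-butyldimethylsilyl)oxy]hept-6-en-2-ynoate, via lithium acetylide 9 (not isolated)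
Conditions: nBuLi, THF, −78 °C; ClCO2Me, −78 → 0 °C
Reagents that add atoms: methyl chloroformate, COC(=O)Cl
Why: Deprotonation of the terminal alkyne and C‑acylation of the acetylide give the ynoate that carries C4–C6.

Step 5
Reactants: 10 methyl (5S)-5-[(tert-butyldimethylsilyl)oxy]hept-6-en-2-ynoate
Product: 12 methyl (2Z,5S)-5-[(tert-butyldimethylsilyl)oxy]-3-methylhepta-2,6-dienoate, via alkenylcuprate 11 (not isolated)
Conditions: Me2CuLi (from CuI and MeLi), THF, −78 °C; MeOH quench at −78 °C; aq. NH4Cl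
Reagents that add atoms: methyllithium, [Li]C
Why: Syn‑carbocupration of the ynoate (conjugate addition) and protonation of the configurationally stable alkenylcuprate at −78 °C put the C3 chain cis to the ester, which fixes the 4Z alkene.

Step 6
Reactants: 12 methyl (2Z,5S)-5-[(tert-butyldimethylsilyl)oxy]-3-methylhepta-2,6-dienoate
Product: 13 (2Z,5S)-5-[(tert-butyldimethylsilyl)oxy]-3-methylhepta-2,6-dien-1-ol
Conditions: iBu2AlH (2.5 equiv), CH2Cl2, −78 °C; aq. potassium sodium tartrate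
Reagents that add atoms: none
Why: 1,2‑Reduction of the enoate by the aluminium hydride at low temperature gives the allylic alcohol without change of alkene geometry.

Step 7
Reactants: 13 (2Z,5S)-5-[(tert-butyldimethylsilyl)oxy]-3-methylhepta-2,6-dien-1-ol
Product: 14 (2Z,5S)-5-[(tert-butyldimethylsilyl)oxy]-3-methylhepta-2,6-dienal
Conditions: activated MnO2 (15 equiv), CH2Cl2, rt
Reagents that add atoms: none
Why: Allylic oxidation with MnO2 is neutral and selective, so the (Z)‑enal is obtained without isomerisation to the E isomer.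

**Eastern fragment**

Step 8
Reactants: 15 (S)-glycidol [(2S)-oxiran-2-ylmethanol]; 16 isopropenylmagnesium bromide
Product: 17 (2R)-4-methylpent-4-ene-1,2-diol
Conditions: 16 (3 equiv), CuI (10 mol %), THF, −40 → 0 °C; aq. NH4Cl
Reagents that add atoms: none
Why: Copper‑catalysed Grignard opening of the epoxide at its terminal carbon (one equivalent is spent on the hydroxyl) adds C9, C10 and C14 and keeps the glycidol stereocentre, which becomes C8 (R).

Step 9
Reactants: 17 (2R)-4-methylpent-4-ene-1,2-diol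
Product: 18 (2R)-1,2-bis[(tert-butyldimethylsilyl)oxy]-4-methylpent-4-ene
Conditions: TBSCl (2.4 equiv), imidazole, DMF, rt
Reagents that add atoms: tert-butyldimethylsilyl chloride, CC(C)(C)[Si](C)(C)Cl
Why: Double silylation protects both hydroxyls so that the primary one can be released selectively in the next step.

Step 10
Reactants: 18 (2R)-1,2-bis[(tert-butyldimethylsilyl)oxy]-4-methylpent-4-ene
Product: 19 (2R)-2-[(tert-butyldimethylsilyl)oxy]-4-methylpent-4-en-1-ol
Conditions: HF·pyridine, pyridine, THF, 0 °C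
Reagents that add atoms: none
Why: Selective desilylation works because the primary silyl ether is cleaved much faster than the hindered secondary one by buffered HF·pyridine.

Step 11
Reactants: 19 (2R)-2-[(tert-butyldimethylsilyl)oxy]-4-methylpent-4-en-1-ol
Product: 20 (2R)-2-[(tert-butyldimethylsilyl)oxy]-4-methylpent-4-enal
Conditions: Dess–Martin periodinane, CH2Cl2, 0 °C → rt
Reagents that add atoms: none
Why: Dess–Martin oxidation is non‑basic, so the α‑silyloxy aldehyde forms without epimerisation of C8.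

Step 12
Reactants: 20 (2R)-2-[(tert-butyldimethylsilyl)oxy]-4-methylpent-4-enal
Product: 21 tert-butyl{[(3R)-1,1-dibromo-5-methylhexa-1,5-dien-3-yl]oxy}dimethylsilane
Conditions: CBr4, PPh3, CH2Cl2, 0 °C
Reagents that add atoms: carbon tetrabromide, BrC(Br)(Br)Br
Why: Ramirez dibromo‑olefination (first stage of the Corey–Fuchs alkyne synthesis) adds the carbon that becomes C11 under neutral conditions.

Step 13
Reactants: 21 tert-butyl{[(3R)-1,1-dibromo-5-methylhexa-1,5-dien-3-yl]oxy}dimethylsilane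
Product: 23 methyl (4R)-4-[(tert-butyldimethylsilyl)oxy]-6-methylhept-6-en-2-ynoate, via lithium acetylide 22 (not isolated)
Conditions: nBuLi (2.1 equiv), THF, −78 °C; ClCO2Me, −78 → 0 °C
Reagents that add atoms: methyl chloroformate, COC(=O)Cl
Why: In the second stage of the Corey–Fuchs sequence, bromine–lithium exchange and loss of LiBr give the lithium acetylide, which is C‑acylated in the same flask to the ynoate (C12).

Step 14
Reactants: 23 methyl (4R)-4-[(tert-butyldimethylsilyl)oxy]-6-methylhept-6-en-2-ynoate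
Product: 25 methyl (2Z,4R)-4-[(tert-butyldimethylsilyl)oxy]-6-methyl-2-[(4,4,5,5-tetramethyl-1,3,2-dioxaborolan-2-yl)methyl]hepta-2,6-dienoate, via alkenylalane 24 (not isolated)
Conditions: iBu2AlH (1.5 equiv), HMPA, THF, 0 °C; then ICH2Bpin, 0 °C → rt
Reagents that add atoms: 2-(iodomethyl)-4,4,5,5-tetramethyl-1,3,2-dioxaborolane, ICB1OC(C)(C)C(C)(C)O1
Why: Syn‑hydroalumination of the ynoate (conjugate hydride delivery by the aluminium hydride–HMPA complex) and alkylation of the α‑aluminio acrylate with retention place C8 trans to the CH2B group, which is the E‑crotyl‑type geometry needed for an anti allylboration.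

**Coupling and end game**

Step 15
Reactants: 14 (2Z,5S)-5-[(tert-butyldimethylsilyl)oxy]-3-methylhepta-2,6-dienal; 25 methyl (2Z,4R)-4-[(tert-butyldimethylsilyl)oxy]-6-methyl-2-[(4,4,5,5-tetramethyl-1,3,2-dioxaborolan-2-yl)methyl]hepta-2,6-dienoate
Product: 27 (4S,5R)-4-[(1R)-1-[(tert-butyldimethylsilyl)oxy]-3-methylbut-3-en-1-yl]-5-[(1Z,4S)-4-[(tert-butyldimethylsilyl)oxy]-2-methylhexa-1,5-dien-1-yl]-3-methylideneoxolan-2-one, via O-boryl adduct 26 (not isolated)
Conditions: Sc(OTf)3 (10 mol %), toluene, −40 °C → rt; then PPTS (cat.), rt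
Reagents that add atoms: none
Why: Lewis acid‑catalysed allylboration through a closed chair transition state (aldehyde chain and C8 both equatorial) gives the anti adduct and hence the trans lactone after lactonisation, while allylic 1,3‑strain against the cis ester holds H‑8 in the alkene plane so that the enal adds anti to the methallyl CH2 and gauche to the silyloxy group, which sets C6 and C7 in the relative configuration of the target.

Step 16
Reactants: 27 (4S,5R)-4-[(1R)-1-[(tert-butyldimethylsilyl)oxy]-3-methylbut-3-en-1-yl]-5-[(1Z,4S)-4-[(tert-butyldimethylsilyl)oxy]-2-methylhexa-1,5-dien-1-yl]-3-methylideneoxolan-2-one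
Product: 28 (3R,6R,7S)-7-[(1R)-1-[(tert-butyldimethylsilyl)oxy]-3-methylbut-3-en-1-yl]-6-[(1Z,4S)-4-[(tert-butyldimethylsilyl)oxy]-2-methylhexa-1,5-dien-1-yl]-1,5-dioxaspiro[2.4]heptan-4-one
Conditions: tBuOOH, nBuLi (gives LiOOtBu), THF, −78 → −20 °C
Reagents that add atoms: tert-butyl hydroperoxide, CC(C)(C)OO
Why: In this Weitz–Scheffer nucleophilic epoxidation the peroxide anion adds to C13 and the lactone enolate closes onto oxygen on the face anti to the bulky C7 substituent (as in alkylations of β‑substituted butyrolactone enolates), which sets C11 with oxygen cis to H‑7, and the electron‑rich alkenes do not react.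

Step 17
Reactants: 28 (3R,6R,7S)-7-[(1R)-1-[(tert-butyldimethylsilyl)oxy]-3-methylbut-3-en-1-yl]-6-[(1Z,4S)-4-[(tert-butyldimethylsilyl)oxy]-2-methylhexa-1,5-dien-1-yl]-1,5-dioxaspiro[2.4]heptan-4-one
Product: 29 (1(10)Z,2S,4Z,6R,7S,8R,11R)-2,8-bis[(tert-butyldimethylsilyl)oxy]-11,13-epoxygermacra-1(10),4-dien-12,6-olide
Conditions: second-generation Hoveyda–Grubbs catalyst (C31H38Cl2N2ORu, 10 mol %), 1,4-benzoquinone (20 mol %), toluene (1 mM), 80 °C
Reagents that add atoms: none
Why: Ring‑closing metathesis between the vinyl group and the 1,1‑disubstituted alkene under high dilution releases ethene and forms the trisubstituted C1=C10 bond, which can only be Z in a ten‑membered ring.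

Step 18
Reactants: 29 (1(10)Z,2S,4Z,6R,7S,8R,11R)-2,8-bis[(tert-butyldimethylsilyl)oxy]-11,13-epoxygermacra-1(10),4-dien-12,6-olide
Product: 30 (1(10)Z,2S,4Z,6R,7S,8R,11S)-2,8-bis[(tert-butyldimethylsilyl)oxy]-13-chloro-11-hydroxygermacra-1(10),4-dien-12,6-olide
Conditions: LiCl (5 equiv), AcOH (3 equiv), THF, rt
Reagents that add atoms: lithium chloride, [Li+].[Cl-]
Why: Acid‑assisted SN2 opening of the glycidic (α,β‑epoxy) lactone by chloride occurs at the unhindered CH2 (C13), so C11 keeps its C–O bond and its configuration.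

Step 19
Reactants: 30 (1(10)Z,2S,4Z,6R,7S,8R,11S)-2,8-bis[(tert-butyldimethylsilyl)oxy]-13-chloro-11-hydroxygermacra-1(10),4-dien-12,6-olide
Product: 31 (1(10)Z,2S,4Z,6R,7R,8R,11S)-13-chloro-2,8,11-trihydroxygermacra-1(10),4-dien-12,6-olide
Conditions: HF·pyridine, pyridine, THF, 0 °C → rt
Reagents that add atoms: none
Why: Fluoride‑mediated desilylation under buffered acidic conditions frees both secondary alcohols without closing the chlorohydrin back to the epoxide or opening the lactone.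

Step 20
Reactants: 31 (1(10)Z,2S,4Z,6R,7R,8R,11S)-13-chloro-2,8,11-trihydroxygermacra-1(10),4-dien-12,6-olide
Product: 32 (1(10)Z,2S,4Z,6R,7R,8R,11S)-2,8-diacetoxy-13-chloro-11-hydroxygermacra-1(10),4-dien-12,6-olide (CNP0182971.4)
Conditions: Ac2O, pyridine, DMAP (5 mol %), CH2Cl2, 0 °C → rt
Reagents that add atoms: acetic anhydride, CC(=O)OC(C)=O
Why: Acylation with Ac2O/pyridine esterifies the two secondary alcohols while the hindered tertiary α‑hydroxy lactone alcohol stays free.

**Compound list**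
1 | (S)-epichlorohydrin, (2S)-2-(chloromethyl)oxirane | ClC[C@@H]1CO1 | starting material
2 | ethynyltrimethylsilane | C#C[Si](C)(C)C | starting material
3 | lithium (trimethylsilyl)acetylide | [Li]C#C[Si](C)(C)C | intermediate
4 | (2S)-1-chloro-5-(trimethylsilyl)pent-4-yn-2-ol | C[Si](C)(C)C#CC[C@H](O)CCl | intermediate
5 | (2S)-2-[3-(trimethylsilyl)prop-2-yn-1-yl]oxirane | C[Si](C)(C)C#CC[C@H]1CO1 | intermediate
6 | (3S)-6-(trimethylsilyl)hex-1-en-5-yn-3-ol | C[Si](C)(C)C#CC[C@H](O)C=C | intermediate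
7 | (3S)-hex-1-en-5-yn-3-ol | C#CC[C@H](O)C=C | intermediate
8 | tert-butyl[(3S)-hex-1-en-5-yn-3-yloxy]dimethylsilane | C#CC[C@H](O[Si](C)(C)C(C)(C)C)C=C | intermediate
9 | lithium acetylide of 8 | [Li]C#CC[C@H](O[Si](C)(C)C(C)(C)C)C=C | intermediate
10 | methyl (5S)-5-[(tert-butyldimethylsilyl)oxy]hept-6-en-2-ynoate | COC(=O)C#CC[C@H](O[Si](C)(C)C(C)(C)C)C=C | intermediate
11 | lithium alkenyl(methyl)cuprate from 10 (Cu cis to the new methyl) | [Li+].C[Cu-]/C(C(=O)OC)=C(\C)C[C@H](O[Si](C)(C)C(C)(C)C)C=C | intermediate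
12 | methyl (2Z,5S)-5-[(tert-butyldimethylsilyl)oxy]-3-methylhepta-2,6-dienoate | COC(=O)/C=C(/C)C[C@H](O[Si](C)(C)C(C)(C)C)C=C | intermediate
13 | (2Z,5S)-5-[(tert-butyldimethylsilyl)oxy]-3-methylhepta-2,6-dien-1-ol | OC/C=C(/C)C[C@H](O[Si](C)(C)C(C)(C)C)C=C | intermediate
14 | (2Z,5S)-5-[(tert-butyldimethylsilyl)oxy]-3-methylhepta-2,6-dienal | O=C/C=C(/C)C[C@H](O[Si](C)(C)C(C)(C)C)C=C | intermediate
15 | (S)-glycidol, (2S)-oxiran-2-ylmethanol | OC[C@H]1CO1 | starting material
16 | isopropenylmagnesium bromide | C=C(C)[Mg]Br | starting material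
17 | (2R)-4-methylpent-4-ene-1,2-diol | C=C(C)C[C@@H](O)CO | intermediate
18 | (2R)-1,2-bis[(tert-butyldimethylsilyl)oxy]-4-methylpent-4-ene | C=C(C)C[C@@H](O[Si](C)(C)C(C)(C)C)CO[Si](C)(C)C(C)(C)C | intermediate
19 | (2R)-2-[(tert-butyldimethylsilyl)oxy]-4-methylpent-4-en-1-ol | C=C(C)C[C@@H](O[Si](C)(C)C(C)(C)C)CO | intermediate
20 | (2R)-2-[(tert-butyldimethylsilyl)oxy]-4-methylpent-4-enal | C=C(C)C[C@@H](O[Si](C)(C)C(C)(C)C)C=O | intermediate
21 | tert-butyl{[(3R)-1,1-dibromo-5-methylhexa-1,5-dien-3-yl]oxy}dimethylsilane | C=C(C)C[C@@H](O[Si](C)(C)C(C)(C)C)C=C(Br)Br | intermediate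
22 | lithium acetylide from 21 | C=C(C)C[C@@H](O[Si](C)(C)C(C)(C)C)C#C[Li] | intermediate
23 | methyl (4R)-4-[(tert-butyldimethylsilyl)oxy]-6-methylhept-6-en-2-ynoate | C=C(C)C[C@@H](O[Si](C)(C)C(C)(C)C)C#CC(=O)OC | intermediate
24 | methyl (2E,4R)-2-(diisobutylalumanyl)-4-[(tert-butyldimethylsilyl)oxy]-6-methylhepta-2,6-dienoate (Al cis to H-3) | C=C(C)C[C@@H](O[Si](C)(C)C(C)(C)C)/C=C(/[Al](CC(C)C)CC(C)C)C(=O)OC | intermediate
25 | methyl (2Z,4R)-4-[(tert-butyldimethylsilyl)oxy]-6-methyl-2-[(4,4,5,5-tetramethyl-1,3,2-dioxaborolan-2-yl)methyl]hepta-2,6-dienoate | C=C(C)C[C@@H](O[Si](C)(C)C(C)(C)C)/C=C(/CB1OC(C)(C)C(C)(C)O1)C(=O)OC | intermediate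
26 | methyl (3S,4R,5Z,8S)-8-[(tert-butyldimethylsilyl)oxy]-3-[(1R)-1-[(tert-butyldimethylsilyl)oxy]-3-methylbut-3-en-1-yl]-6-methyl-2-methylidene-4-[(4,4,5,5-tetramethyl-1,3,2-dioxaborolan-2-yl)oxy]deca-5,9-dienoate | C=C(C(=O)OC)[C@H]([C@@H](CC(C)=C)O[Si](C)(C)C(C)(C)C)[C@H](OB1OC(C)(C)C(C)(C)O1)/C=C(/C)C[C@H](O[Si](C)(C)C(C)(C)C)C=C | intermediate
27 | (4S,5R)-4-[(1R)-1-[(tert-butyldimethylsilyl)oxy]-3-methylbut-3-en-1-yl]-5-[(1Z,4S)-4-[(tert-butyldimethylsilyl)oxy]-2-methylhexa-1,5-dien-1-yl]-3-methylideneoxolan-2-one | C=C1C(=O)O[C@H](/C=C(/C)C[C@H](O[Si](C)(C)C(C)(C)C)C=C)[C@H]1[C@@H](CC(C)=C)O[Si](C)(C)C(C)(C)C | intermediate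
28 | (3R,6R,7S)-7-[(1R)-1-[(tert-butyldimethylsilyl)oxy]-3-methylbut-3-en-1-yl]-6-[(1Z,4S)-4-[(tert-butyldimethylsilyl)oxy]-2-methylhexa-1,5-dien-1-yl]-1,5-dioxaspiro[2.4]heptan-4-one | O=C1O[C@H](/C=C(/C)C[C@H](O[Si](C)(C)C(C)(C)C)C=C)[C@@H]([C@@H](CC(C)=C)O[Si](C)(C)C(C)(C)C)[C@@]12CO2 | intermediate
29 | (1(10)Z,2S,4Z,6R,7S,8R,11R)-2,8-bis[(tert-butyldimethylsilyl)oxy]-11,13-epoxygermacra-1(10),4-dien-12,6-olide | CC(C)(C)[Si](C)(C)O[C@@H]1/C=C(/C)C[C@@H](O[Si](C)(C)C(C)(C)C)[C@@H]2[C@@H](/C=C(/C)C1)OC(=O)[C@]23CO3 | intermediate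
30 | (1(10)Z,2S,4Z,6R,7S,8R,11S)-2,8-bis[(tert-butyldimethylsilyl)oxy]-13-chloro-11-hydroxygermacra-1(10),4-dien-12,6-olide | CC(C)(C)[Si](C)(C)O[C@@H]1/C=C(/C)C[C@@H](O[Si](C)(C)C(C)(C)C)[C@@H]2[C@@H](/C=C(/C)C1)OC(=O)[C@]2(O)CCl | intermediate
31 | (1(10)Z,2S,4Z,6R,7R,8R,11S)-13-chloro-2,8,11-trihydroxygermacra-1(10),4-dien-12,6-olide | O[C@@H]1/C=C(/C)C[C@@H](O)[C@@H]2[C@@H](/C=C(/C)C1)OC(=O)[C@]2(O)CCl | intermediate
32 | (3S,3aR,4R,6Z,8S,10Z,11aR)-3-(chloromethyl)-3-hydroxy-6,10-dimethyl-2-oxo-2,3,3a,4,5,8,9,11a-octahydrocyclodeca[b]furan-4,8-diyl diacetate | CC(=O)O[C@@H]1/C=C(/C)C[C@@H](OC(C)=O)[C@@H]2[C@@H](/C=C(/C)C1)OC(=O)[C@]2(O)CCl | target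

**Step count**
Total: 20 steps (7 western, 7 eastern, 6 after the union).
Longest linear sequence: 13 steps (steps 1–7 then 15–20; the eastern line, steps 8–14 then 15–20, is equally long).

**Three steps most likely to fail**

Step 15, the allylboration/lactonisation. The 2‑alkoxycarbonyl allylboronate is deactivated, the enal is a sluggish partner, the facial bias from C8 is only predicted, and any loss of geometry in step 14 shows up here.

Step 16, the nucleophilic epoxidation. Facial selectivity at C11 rests on substrate control, and the lactone could suffer from the peroxide base. The fallback is a reagent‑controlled Sharpless epoxidation, setting out from 27. Reduction with iBu2AlH (CH2Cl2, −78 → 0 °C) gives (3S,4R,5Z,8S)-8-[(tert-butyldimethylsilyl)oxy]-3-[(1R)-1-[(tert-butyldimethylsilyl)oxy]-3-methylbut-3-en-1-yl]-6-methyl-2-methylidenedeca-5,9-diene-1,4-diol F1. Ti(OiPr)4, L-(+)-diethyl tartrate and tBuOOH (CH2Cl2, −20 °C) should epoxidise its 2‑substituted primary allylic alcohol, giving the (11S)-11,13-epoxide of F1 F2. Oxidative lactonisation with TEMPO/PhI(OAc)2 then closes the 1,4‑diol to 28, where the route is rejoined.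

Step 17, the ring‑closing metathesis. The vinyl group sits next to a bulky silyloxy group, and a strained ten‑membered ring with a trisubstituted alkene must form. The fallback is ring closure on the desilylated triol, where a free allylic hydroxyl at C2 speeds up metathesis and the silyl bulk is gone; it sets out from 28. LiCl/AcOH in THF gives (3S,4S,5R)-3-(chloromethyl)-3-hydroxy-4-[(1R)-1-[(tert-butyldimethylsilyl)oxy]-3-methylbut-3-en-1-yl]-5-[(1Z,4S)-4-[(tert-butyldimethylsilyl)oxy]-2-methylhexa-1,5-dien-1-yl]oxolan-2-one F3. HF·pyridine gives (3S,4R,5R)-3-(chloromethyl)-3-hydroxy-4-[(1R)-1-hydroxy-3-methylbut-3-en-1-yl]-5-[(1Z,4S)-4-hydroxy-2-methylhexa-1,5-dien-1-yl]oxolan-2-one F4. Ring‑closing metathesis of F4 with the second-generation Grubbs catalyst (C46H65Cl2N2PRu) in dilute CH2Cl2 at reflux gives 31, where the route is rejoined.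

**Further compounds**
F1 | step 16 | (3S,4R,5Z,8S)-8-[(tert-butyldimethylsilyl)oxy]-3-[(1R)-1-[(tert-butyldimethylsilyl)oxy]-3-methylbut-3-en-1-yl]-6-methyl-2-methylidenedeca-5,9-diene-1,4-diol | C=C(CO)[C@H]([C@@H](CC(C)=C)O[Si](C)(C)C(C)(C)C)[C@H](O)/C=C(/C)C[C@H](O[Si](C)(C)C(C)(C)C)C=C
F2 | step 16 | (11S)-11,13-epoxide of F1 | OC[C@]1(CO1)[C@H]([C@@H](CC(C)=C)O[Si](C)(C)C(C)(C)C)[C@H](O)/C=C(/C)C[C@H](O[Si](C)(C)C(C)(C)C)C=C
F3 | step 17 | (3S,4S,5R)-3-(chloromethyl)-3-hydroxy-4-[(1R)-1-[(tert-butyldimethylsilyl)oxy]-3-methylbut-3-en-1-yl]-5-[(1Z,4S)-4-[(tert-butyldimethylsilyl)oxy]-2-methylhexa-1,5-dien-1-yl]oxolan-2-one | O=C1O[C@H](/C=C(/C)C[C@H](O[Si](C)(C)C(C)(C)C)C=C)[C@@H]([C@@H](CC(C)=C)O[Si](C)(C)C(C)(C)C)[C@@]1(O)CCl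
F4 | step 17 | (3S,4R,5R)-3-(chloromethyl)-3-hydroxy-4-[(1R)-1-hydroxy-3-methylbut-3-en-1-yl]-5-[(1Z,4S)-4-hydroxy-2-methylhexa-1,5-dien-1-yl]oxolan-2-one | O=C1O[C@H](/C=C(/C)C[C@H](O)C=C)[C@@H]([C@@H](CC(C)=C)O)[C@@]1(O)CCl
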